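A direct plan would methylate 2,4,6-trihydroxybenzaldehyde A1 once at O-4 to 2,6-dihydroxy-4-methoxybenzaldehyde A2, Dakin-oxidise A2 to 5-methoxybenzene-1,2,3-triol A3 and C-acylate A3 to the dihydrochalcone 1-(2,3,4-trihydroxy-6-methoxyphenyl)-3-phenylpropan-1-one A4.
It would finish with an acid-mediated Friedel–Crafts hydroxyalkylation of A4 by phenylpyruvic acid A5, lactonisation to 3-benzyl-3,6,7-trihydroxy-4-methoxy-5-(3-phenylpropanoyl)-1-benzofuran-2(3H)-one A6 and dehydration of A6 to the target.
Its weakest steps would be these three.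
The final cascade: it would have to make a C–C bond at the only free, doubly flanked carbon of A4, a ring deactivated by its chelated ketone, while the enolisable α-keto acid A5 would tend to self-condense, and it would leave ring closure, dehydration and alkene geometry to one unprecedented operation on the most advanced material.
The Dakin oxidation of A2: it would spend a step to reach A3, a plain tetraoxygenated benzene that is an air- and peroxide-sensitive free triol and would have to be carried unprotected.
The mono-methylation of A1 with one equivalent of a methylating agent: selectivity for O-4 over di- and C-methylation would rest on a small acidity difference, so half of the steps would only dress a simple benzene.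

The retrosynthesis first cuts the exocyclic C3=CH bond (aldol condensation with benzaldehyde) and then dismantles ring A, the benzene ring, in one [3+2+1] Dötz disconnection of C4–C5, C6–C7 and C7–C7a.
This leaves a furyl(methoxy)carbene complex of zerovalent chromium (C4 with its OMe, C3a, C7a and the whole five-membered O-ring, held as the silyloxyfuran of a butenolide), one CO ligand (C7 and its OH) and an alkoxy ynone (C5 with the complete 3-phenylpropanoyl chain, C6 with its oxygen).
The feature that permits this: in ring A, C4–OMe and C7–OH stand para (a hydroquinone monomethyl ether, the signature of this benzannulation), C5 and C6 carry acyl and oxygen, and the C3a–C7a edge belongs to a lactone that is the keto form of a 2-hydroxyfuran.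
The five-membered ring therefore comes first, ring A is built onto it last, and the lactone is unveiled only afterwards.
No triphenol is methylated selectively, no free polyphenol is oxidised or acylated, and no C–C bond is forced onto a crowded arene carbon: all six substituents of ring A arrive with the ring.

Key step: step 5

Assumption: 4-bromofuran-2(5H)-one is taken as a catalogue compound; all other starting materials are bulk chemicals.

**Route**

Step 1
Reactants: 1 4-bromofuran-2(5H)-one
Product: 2 [(4-bromofuran-2-yl)oxy]tri(propan-2-yl)silane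
Conditions: TIPSOTf (1.1 equiv), Et3N (1.5 equiv), CH2Cl2, 0 °C → rt; filtration through basic Al2O3
Reagents that add atoms: triisopropylsilyl trifluoromethanesulfonate, CC(C)[Si](OS(=O)(=O)C(F)(F)F)(C(C)C)C(C)C
Why: Soft enolisation and O-silylation of a butenolide (silyl dienol ether formation) should give the aromatic 2-silyloxyfuran, the bulky silyl group being chosen to survive the organometallic steps; no stereocentre is involved.

Step 2
Reactants: 2 [(4-bromofuran-2-yl)oxy]tri(propan-2-yl)silane
Product: 5 pentacarbonyl{methoxy[5-(triisopropylsilyloxy)furan-3-yl]methylidene}chromium, via lithiofuran 3 (not isolated), via acyl chromate 4 (not isolated)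
Conditions: t-BuLi (2.0 equiv), Et2O, –78 °C; Cr(CO)6 (1.05 equiv), –78 → 0 °C; then MeOTf (1.2 equiv), CH2Cl2, 0 °C; Ar
Reagents that add atoms: Cr(CO)6, O=C=[Cr](=C=O)(=C=O)(=C=O)(=C=O)=C=O; methyl trifluoromethanesulfonate, COS(=O)(=O)C(F)(F)F
Why: Fischer carbene synthesis, in which bromine–lithium exchange gives the β-furyllithium 3, this adds to a CO ligand of Cr(CO)6, and the hard acylate oxygen of 4 should be O-methylated faster than the silyl ketene acetal carbon can react, as in the preparation of the parent furan-3-yl complex; no stereocentre is involved.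

Step 3
Reactants: 6 propan-2-ol; 7 trichloroethene; 8 3-phenylpropanal
Product: 11 rac-5-phenyl-1-(propan-2-yloxy)pent-1-yn-3-ol, via dichlorovinyl ether 9 (not isolated), via lithium alkynide 10 (not isolated)
Conditions: 6, KH (1.05 equiv), THF, rt; 7, –50 °C → rt; n-BuLi (2.2 equiv), –78 → –40 °C; 8 (0.8 equiv), –78 °C; sat. aq NH4Cl; Et3N-treated silica
Reagents that add atoms: none
Why: Greene-type ynol ether synthesis (alkoxide addition to dichloroethyne formed in situ, then elimination and chlorine–lithium exchange) followed by 1,2-addition of the alkynide to the aldehyde should give the alkynol, whose carbinol centre forms racemic and is removed in the next step.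

Step 4
Reactants: 11 rac-5-phenyl-1-(propan-2-yloxy)pent-1-yn-3-ol
Product: 12 5-phenyl-1-(propan-2-yloxy)pent-1-yn-3-one
Conditions: activated MnO2 (15 equiv), CH2Cl2, rt
Reagents that add atoms: none
Why: Oxidation of a propargylic alcohol with MnO2 under neutral conditions, which the acid-sensitive ynol ether tolerates, should give the push–pull alkoxy ynone and erase the only stereocentre.

Step 5
Reactants: 5 pentacarbonyl{methoxy[5-(triisopropylsilyloxy)furan-3-yl]methylidene}chromium; 12 5-phenyl-1-(propan-2-yloxy)pent-1-yn-3-one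
Product: 16 1-{7-hydroxy-4-methoxy-6-(propan-2-yloxy)-2-[(triisopropylsilyl)oxy]-1-benzofuran-5-yl}-3-phenylpropan-1-one, via chromium vinylcarbene 13 (not isolated), via chromium vinylketene 14 (not isolated), via cyclohexadienone 15 (not isolated)
Conditions: 12 (1.5 equiv), THF (0.05 M), 50 °C, Ar; then air, rt; Et3N-treated silica
Reagents that add atoms: none
Why: Dötz benzannulation: loss of one CO from 5 lets ynone 12 insert into the Cr=C bond to give vinylcarbene 13, a CO ligand then inserts to give the chromium-bound dienylketene 14, and 6π-electrocyclisation of 14 onto the furan, enolisation of dienone 15 and loss of the metal on exposure to air should give phenol 16. The closest known reaction type is the benzannulation of furyl(methoxy)carbene complexes of zerovalent chromium with alkoxy-substituted alkynes and alkynyl ketones, which gives 4,7-dioxygenated benzofurans of the khellinone substitution pattern. Ring A is the only ring closed, by a thermal 6π-electrocyclisation in which the ketene carbon (C7) bonds to furan C-2 (C7a), the five-membered ring being present already. The only new sp3 centre, C7a of 15, is transient and is erased by aromatisation, so no stereocentre has to be controlled. The step needs the alkyne to insert so that its acyl-bearing carbon bonds to the carbene carbon (C5 next to C4–OMe) and its alkoxy-bearing carbon becomes the new, oxygen-stabilised carbene carbon that takes up CO (C6 next to C7–OH), and the push–pull polarisation of the alkoxy ynone, whose enolate-like carbon is the nucleophilic terminus, should secure this sense. Closure must occur at furan C-2 and not at C-4, which the fixed C2=C3 double bond of the furan ensures (closure at C-4 would give an o-quinoid isobenzofuran), while the carbene methoxy group and the inserted CO fix 4-OMe and 7-OH without any selective alkylation.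

Step 6
Reactants: 16 1-{7-hydroxy-4-methoxy-6-(propan-2-yloxy)-2-[(triisopropylsilyl)oxy]-1-benzofuran-5-yl}-3-phenylpropan-1-one
Product: 17 6,7-dihydroxy-4-methoxy-5-(3-phenylpropanoyl)-1-benzofuran-2(3H)-one
Conditions: BCl3 (3 equiv), CH2Cl2, –78 → –20 °C; then THF–1 M aq HCl, rt; Ar
Reagents that add atoms: none
Why: Lewis-acid cleavage of an isopropyl aryl ether (boron chelated between the ketone and O-6, the secondary alkyl group leaving far faster than methyl) and protodesilylation of the silyl ketene acetal on acidic work-up should unveil the catechol and the lactone in one operation; no stereocentre is involved.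

Step 7
Reactants: 17 6,7-dihydroxy-4-methoxy-5-(3-phenylpropanoyl)-1-benzofuran-2(3H)-one; 18 benzaldehyde
Product: 20 (Z)-3-benzylidene-6,7-dihydroxy-4-methoxy-5-(3-phenylpropanoyl)-1-benzofuran-2(3H)-one, via aldol adduct 19 (not isolated)
Conditions: 18 (1.3 equiv), conc. HCl (cat.), AcOH, 60 °C, Ar
Reagents that add atoms: none
Why: Acid-catalysed Knoevenagel-type aldol condensation at the highly enolisable lactone C-3, the method used for aurones and isoaurones of polyphenols, should give the benzylidene lactone after loss of water from 19, and the geometry should settle at Z under the reversible acidic conditions because an E phenyl group would clash with 4-OMe; no stereocentre remains.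

**Compound list**

1 | 4-bromofuran-2(5H)-one | O=C1C=C(Br)CO1 | starting material
2 | [(4-bromofuran-2-yl)oxy]tri(propan-2-yl)silane | CC(C)[Si](Oc1cc(Br)co1)(C(C)C)C(C)C | intermediate
3 | {5-[(triisopropylsilyl)oxy]furan-3-yl}lithium (not isolated) | [Li]c1coc(O[Si](C(C)C)(C(C)C)C(C)C)c1 | intermediate
4 | lithium pentacarbonyl{oxido[5-(triisopropylsilyloxy)furan-3-yl]methylidene}chromate (not isolated) | [Li+].[O-]C(c1coc(O[Si](C(C)C)(C(C)C)C(C)C)c1)=[Cr](=C=O)(=C=O)(=C=O)(=C=O)=C=O | intermediate
5 | pentacarbonyl{methoxy[5-(triisopropylsilyloxy)furan-3-yl]methylidene}chromium (Fischer carbene of zerovalent chromium) | COC(c1coc(O[Si](C(C)C)(C(C)C)C(C)C)c1)=[Cr](=C=O)(=C=O)(=C=O)(=C=O)=C=O | intermediate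
6 | propan-2-ol | CC(C)O | starting material
7 | trichloroethene | ClC=C(Cl)Cl | starting material
8 | 3-phenylpropanal | O=CCCc1ccccc1 | starting material
9 | (E)-1,2-dichloro-1-(propan-2-yloxy)ethene (not isolated) | CC(C)O/C(Cl)=C\Cl | intermediate
10 | lithium (propan-2-yloxy)ethynide (not isolated) | [Li]C#COC(C)C | intermediate
11 | rac-5-phenyl-1-(propan-2-yloxy)pent-1-yn-3-ol | CC(C)OC#CC(O)CCc1ccccc1 | intermediate
12 | 5-phenyl-1-(propan-2-yloxy)pent-1-yn-3-one | CC(C)OC#CC(=O)CCc1ccccc1 | intermediate
13 | tetracarbonyl{3-methoxy-2-(3-phenylpropanoyl)-1-(propan-2-yloxy)-3-[5-(triisopropylsilyloxy)furan-3-yl]prop-2-en-1-ylidene}chromium (vinylcarbene complex, not isolated) | CC(C)OC(=[Cr](=C=O)(=C=O)(=C=O)=C=O)C(C(=O)CCc1ccccc1)=C(OC)c1coc(O[Si](C(C)C)(C(C)C)C(C)C)c1 | intermediate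
14 | 4-methoxy-3-(3-phenylpropanoyl)-2-(propan-2-yloxy)-4-[5-(triisopropylsilyloxy)furan-3-yl]buta-1,3-dien-1-one bound η4 to a Cr(CO)3 fragment (dienylketene complex, not isolated) | CC(C)OC(=C=O)C(C(=O)CCc1ccccc1)=C(OC)c1coc(O[Si](C(C)C)(C(C)C)C(C)C)c1.[Cr](=C=O)(=C=O)=C=O | intermediate
15 | 4-methoxy-5-(3-phenylpropanoyl)-6-(propan-2-yloxy)-2-[(triisopropylsilyl)oxy]-1-benzofuran-7(7aH)-one bound to a Cr(CO)3 fragment (racemic at C7a, not isolated) | COC1=C2C=C(O[Si](C(C)C)(C(C)C)C(C)C)OC2C(=O)C(OC(C)C)=C1C(=O)CCc1ccccc1.[Cr](=C=O)(=C=O)=C=O | intermediate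
16 | 1-{7-hydroxy-4-methoxy-6-(propan-2-yloxy)-2-[(triisopropylsilyl)oxy]-1-benzofuran-5-yl}-3-phenylpropan-1-one | COc1c(C(=O)CCc2ccccc2)c(OC(C)C)c(O)c2oc(O[Si](C(C)C)(C(C)C)C(C)C)cc12 | intermediate
17 | 6,7-dihydroxy-4-methoxy-5-(3-phenylpropanoyl)-1-benzofuran-2(3H)-one | COc1c(C(=O)CCc2ccccc2)c(O)c(O)c2OC(=O)Cc12 | intermediate
18 | benzaldehyde | O=Cc1ccccc1 | starting material
19 | 6,7-dihydroxy-3-[hydroxy(phenyl)methyl]-4-methoxy-5-(3-phenylpropanoyl)-1-benzofuran-2(3H)-one (mixture of racemic diastereomers, not isolated) | COc1c(C(=O)CCc2ccccc2)c(O)c(O)c2OC(=O)C(C(O)c3ccccc3)c12 | intermediate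
20 | (Z)-3-benzylidene-6,7-dihydroxy-4-methoxy-5-(3-phenylpropanoyl)-1-benzofuran-2(3H)-one | COc1c(C(=O)CCc2ccccc2)c(O)c(O)c2c1/C(=C/c1ccccc1)C(=O)O2 | target

**Step count and risks**

Total steps: 7. Longest linear sequence: 5 (steps 1, 2, 5, 6, 7; the alkyne branch, steps 3, 4, 5, 6, 7, is equally long).

The three steps most likely to fail:

Step 5. The alkyne may insert in the opposite sense, the chromium ketene may be trapped by the neighbouring ketone oxygen or ring closure may occur without CO insertion, and the ynol ether may slowly lose propene at 50 °C. The fallback sets out from 2, uses 8 as well, and comes back at 16. The same dienylketene would be generated without a metal, by electrocyclic opening of a cyclobutenone (Moore-type ring expansion). Lithiofuran 3, made from 2 as in step 2, would be added to diisopropyl squarate at –78 °C and the alkoxide trapped with MeOTf to give 4-methoxy-2,3-di(propan-2-yloxy)-4-{5-[(triisopropylsilyl)oxy]furan-3-yl}cyclobut-2-en-1-one F1. Aldehyde 8 would be converted with propane-1,3-dithiol and BF3·OEt2 into 2-(2-phenylethyl)-1,3-dithiane F2. The 2-lithio derivative of F2 would be made with n-BuLi and would add to F1 at its remaining carbonyl group, and treatment of the adduct with trifluoroacetic anhydride and then aqueous NaHCO3 would transpose the enone with loss of propan-2-ol to give 4-methoxy-3-[2-(2-phenylethyl)-1,3-dithian-2-yl]-2-(propan-2-yloxy)-4-{5-[(triisopropylsilyl)oxy]furan-3-yl}cyclobut-2-en-1-one F3. Heating F3 in toluene at 110 °C would give 4-methoxy-5-[2-(2-phenylethyl)-1,3-dithian-2-yl]-6-(propan-2-yloxy)-2-[(triisopropylsilyl)oxy]-1-benzofuran-7-ol F4 by 4π opening with the methoxy group turning outward, 6π closure onto furan C-2 and enolisation. Here the order of the two additions, not an insertion, fixes the regiochemistry. MeI and CaCO3 in aqueous MeCN would then unmask the ketone of F4 to give 16.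

Step 2. The β-furyllithium may isomerise to the α-lithio isomer or fragment before it acylates Cr(CO)6, and the silyl ketene acetal may be C-alkylated or desilylated during the O-methylation. The fallback sets out from 12 and comes back at 17; it introduces the 2-oxygen only after the benzannulation. The parent complex pentacarbonyl[furan-3-yl(methoxy)methylidene]chromium F5 would be made from 3-bromofuran by the sequence of step 2 and heated with 12 as in step 5 to give 1-[7-hydroxy-4-methoxy-6-(propan-2-yloxy)-1-benzofuran-5-yl]-3-phenylpropan-1-one F6. C–H borylation of F6 with B2pin2 and [Ir(OMe)(cod)]2/4,4′-di-tert-butyl-2,2′-bipyridine, which is selective for C-2 of benzofurans, would give 1-[7-hydroxy-4-methoxy-6-(propan-2-yloxy)-2-(4,4,5,5-tetramethyl-1,3,2-dioxaborolan-2-yl)-1-benzofuran-5-yl]-3-phenylpropan-1-one F7. Oxidation of F7 with NaBO3 in aqueous THF would give 7-hydroxy-4-methoxy-5-(3-phenylpropanoyl)-6-(propan-2-yloxy)-1-benzofuran-2(3H)-one F8, and treatment of F8 with BCl3 as in step 6 would give 17.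

Step 6. Chelation-assisted loss of the 4-O-methyl group may accompany loss of the isopropyl group (over-dealkylation beside the ketone). The fallback sets out from 8 and comes back at 17; it carries the 6-oxygen as a 2-(trimethylsilyl)ethyl ether, which leaves by fluoride-induced fragmentation and not by Lewis-acid dealkylation. 2-(Trimethylsilyl)ethanol would take the place of 6 in step 3, its alkoxide being formed with NaH at 0 °C to avoid fragmentation of the β-silyl alkoxide, to give 5-phenyl-1-[2-(trimethylsilyl)ethoxy]pent-1-yn-3-ol F9, and oxidation of F9 with MnO2 as in step 4 would give 5-phenyl-1-[2-(trimethylsilyl)ethoxy]pent-1-yn-3-one F10. Benzannulation of F10 with 5 as in step 5 would give 1-{7-hydroxy-4-methoxy-2-[(triisopropylsilyl)oxy]-6-[2-(trimethylsilyl)ethoxy]-1-benzofuran-5-yl}-3-phenylpropan-1-one F11. Treatment of F11 with Bu4NF in THF at 50 °C under argon, followed by AcOH, would remove both silicon groups, with loss of ethene from the ether, to give 17, a methyl ether being inert to fluoride.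

**Further compounds**

F1 | step 5 | 4-methoxy-2,3-di(propan-2-yloxy)-4-{5-[(triisopropylsilyl)oxy]furan-3-yl}cyclobut-2-en-1-one | COC1(c2coc(O[Si](C(C)C)(C(C)C)C(C)C)c2)C(OC(C)C)=C(OC(C)C)C1=O
F2 | step 5 | 2-(2-phenylethyl)-1,3-dithiane | C1CSC(CCc2ccccc2)SC1
F3 | step 5 | 4-methoxy-3-[2-(2-phenylethyl)-1,3-dithian-2-yl]-2-(propan-2-yloxy)-4-{5-[(triisopropylsilyl)oxy]furan-3-yl}cyclobut-2-en-1-one | COC1(c2coc(O[Si](C(C)C)(C(C)C)C(C)C)c2)C(C2(CCc3ccccc3)SCCCS2)=C(OC(C)C)C1=O
F4 | step 5 | 4-methoxy-5-[2-(2-phenylethyl)-1,3-dithian-2-yl]-6-(propan-2-yloxy)-2-[(triisopropylsilyl)oxy]-1-benzofuran-7-ol | COc1c(C2(CCc3ccccc3)SCCCS2)c(OC(C)C)c(O)c2oc(O[Si](C(C)C)(C(C)C)C(C)C)cc12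
F5 | step 2 | pentacarbonyl[furan-3-yl(methoxy)methylidene]chromium | COC(c1ccoc1)=[Cr](=C=O)(=C=O)(=C=O)(=C=O)=C=O
F6 | step 2 | 1-[7-hydroxy-4-methoxy-6-(propan-2-yloxy)-1-benzofuran-5-yl]-3-phenylpropan-1-one | COc1c(C(=O)CCc2ccccc2)c(OC(C)C)c(O)c2occc12
F7 | step 2 | 1-[7-hydroxy-4-methoxy-6-(propan-2-yloxy)-2-(4,4,5,5-tetramethyl-1,3,2-dioxaborolan-2-yl)-1-benzofuran-5-yl]-3-phenylpropan-1-one | COc1c(C(=O)CCc2ccccc2)c(OC(C)C)c(O)c2oc(B3OC(C)(C)C(C)(C)O3)cc12
F8 | step 2 | 7-hydroxy-4-methoxy-5-(3-phenylpropanoyl)-6-(propan-2-yloxy)-1-benzofuran-2(3H)-one | COc1c(C(=O)CCc2ccccc2)c(OC(C)C)c(O)c2OC(=O)Cc12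
F9 | step 6 | 5-phenyl-1-[2-(trimethylsilyl)ethoxy]pent-1-yn-3-ol | C[Si](C)(C)CCOC#CC(O)CCc1ccccc1
F10 | step 6 | 5-phenyl-1-[2-(trimethylsilyl)ethoxy]pent-1-yn-3-one | C[Si](C)(C)CCOC#CC(=O)CCc1ccccc1
F11 | step 6 | 1-{7-hydroxy-4-methoxy-2-[(triisopropylsilyl)oxy]-6-[2-(trimethylsilyl)ethoxy]-1-benzofuran-5-yl}-3-phenylpropan-1-one | COc1c(C(=O)CCc2ccccc2)c(OCC[Si](C)(C)C)c(O)c2oc(O[Si](C(C)C)(C(C)C)C(C)C)cc12
A1 | direct plan | 2,4,6-trihydroxybenzaldehyde | O=Cc1c(O)cc(O)cc1O
A2 | direct plan | 2,6-dihydroxy-4-methoxybenzaldehyde | COc1cc(O)c(C=O)c(O)c1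
A3 | direct plan | 5-methoxybenzene-1,2,3-triol | COc1cc(O)c(O)c(O)c1
A4 | direct plan | 1-(2,3,4-trihydroxy-6-methoxyphenyl)-3-phenylpropan-1-one | COc1cc(O)c(O)c(O)c1C(=O)CCc1ccccc1
A5 | direct plan | phenylpyruvic acid (2-oxo-3-phenylpropanoic acid) | OC(=O)C(=O)Cc1ccccc1
A6 | direct plan | 3-benzyl-3,6,7-trihydroxy-4-methoxy-5-(3-phenylpropanoyl)-1-benzofuran-2(3H)-one | COc1c(C(=O)CCc2ccccc2)c(O)c(O)c2OC(=O)C(O)(Cc3ccccc3)c12
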